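The earlier runs and the new flask were computed for an exercise, noise included.

3 questions stand on this flask: two excesses and a conversion.

1. excess of left-handed product over right-handed product in the product at 50 min
2. excess of left-handed product over right-handed product in the product at 40 h
3. part of the left-handed substrate and right-handed substrate charged together that has reacted at 40 h

in all of them: left-handed substrate 20 mM; right-handed substrate 20 mM; racemization catalyst 28 µM

|  | reagent | free catalyst | remark | time |
|---|---|---|---|---|
| epsilon | 50 mM | 34 µM | run made earlier |  |
| zeta | 50 mM | 53 µM | run made earlier |  |
| delta | 25 mM | 24 µM | run made earlier |  |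
| flask | 50.0 mM | 24 µM |  | 40 h |

| run | time / h | left-handed product / % | right-handed product / % |
|---|---|---|---|
| epsilon | 12.0 | 7.3 | 4.0 |
| epsilon | 25.0 | 6.3 | 4.1 |
| epsilon | 40.0 | 7.2 | 4.2 |
| epsilon | 50.0 | 7.1 | 4.7 |
| zeta | 12.0 | 10.7 | 6.7 |
| zeta | 25.0 | 10.9 | 6.0 |
| zeta | 40.0 | 11.1 | 7.0 |
| zeta | 50.0 | 10.9 | 5.6 |
| delta | 4.00 | 2.9 | 1.5 |
| delta | 8.00 | 4.2 | 1.5 |
| delta | 20.0 | 5.0 | 2.2 |
| delta | 50.0 | 5.3 | 3.2 |

(readings scatter by 0.5 percentage points)

- free catalyst is single-handed; left-handed substrate and right-handed substrate are mirror images of each other, charged as a racemate, each of them at the stated concentration
- what was read earlier has a scatter of 0.5 percentage points, one standard deviation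
- steps thought possible: reagent + free catalyst + left-handed substrate -> free catalyst + left-handed product; reagent + free catalyst + right-handed substrate -> free catalyst + right-handed product; left-handed substrate + racemization catalyst <-> right-handed substrate + racemization catalyst; 2 racemization catalyst -> spent catalyst A; reagent + free catalyst -> spent catalyst B
- an excess is the difference of the two amounts in percent of their sum
- an excess is below zero if the other one leads

We start by following one molecule of free catalyst. At each fork it either turns a substrate or dies, and reagent stands in both steps, so the reagent charge cancels from the odds. Epsilon and zeta are flat from 12.0 h, with mean total product 11.2% and 17.2%. Pooled, they give T = 131, the turnovers per free catalyst charged, or turnover number.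

The second way is delta, with half the reagent and another catalyst charge. Its readings at 20.0 h and 50.0 h average 7.85%, which gives 131 turnovers. The two ways agree, so we trust T, and for the flask it gives 7.85% reacted.

For the excess the same two ways part. Epsilon and zeta pooled read 25.7%, while delta reads 34.9%. Delta is the one that cheats: the same scatter of 0.5 percentage points falls on a mean total of 6.45%, which is smaller than the 14.2% of the other two. We therefore commit to 25.7% for the flask at both times.

The forecast, holding that “the free catalyst is dying, not the substrate running out”, gives 8% reacted with excesses of 30% and 28.5%. Its conversion is close to ours, but its early excess stands above ours.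

The flask gives 24.8% at 50 min, 24.6% at 40 h and 8.00% reacted, which is 133 turnovers per catalyst charged. The forecast's early excess is 5.2 points too high.

    reagent + free catalyst + left-handed substrate → free catalyst + left-handed product (k = 30000 /M²/h)
    reagent + free catalyst + right-handed substrate → free catalyst + right-handed product (k = 18000 /M²/h)
    left-handed substrate + racemization catalyst ⇌ right-handed substrate + racemization catalyst, rate k3*[racemization catalyst]*[left-handed substrate] forward; the back reaction follows from the equilibrium constant (k = 8700 /M/h)
    2 racemization catalyst → spent catalyst A (k = 420 /M/h)
    reagent + free catalyst → spent catalyst B (k = 6.90 /M/h)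

With concentrations held at their charge, the half-life of reagent by the left-handed turning is 48 h, against 170 d by the step to spent catalyst B. At 40.0 h the flask holds free catalyst at 0% of its charge, with 92% of the left-handed substrate still there. For a neighbour, the same flask with 0.060 mM of free catalyst, T gives 19.6% reacted; the computed neighbour flask reaches 18.8%.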